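Slowness can be read from the fraction left rather than from the fraction made. Let τ be the time constant of starting material A: elapsed time divided by the natural logarithm of charged over remaining, the inverse of a pseudo-first-order constant.

| flask | starting material | second substrate | enzyme | remark | time |
|---|---|---|---|---|---|
| teal | 0.14 M | 0.10 M | 20 µM | run made earlier |  |
| green | 0.41 M | 0.10 M | 20 µM | run made earlier |  |
| blue | 0.10 M | 0.15 M | 20 µM | run made earlier |  |
| Sunday's | 0.30 M | 0.400 M | 20 µM |  | 50 min |
| Saturday's | 0.10 M | 0.100 M | 20 µM |  | 50 min |

- teal (time / min: product / %): 2.00: 0; 4.00: 1.0; 8.00: 0.6; 12.0: 4.2; 25.0: 6.6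
- green (time / min: product / %): 2.00: 0; 6.00: 0.5; 12.0: 0.9; 20.0: 2.3; 25.0: 4.8
- blue (time / min: product / %): 2.00: 0.3; 4.00: 1.8; 8.00: 3.7; 12.0: 5.6; 25.0: 10.2

(scatter of a reading: 1 percentage point)

- on the list of suspects stand: second substrate + starting complex <-> ternary complex; starting material + enzyme <-> starting complex; ternary complex <-> enzyme + product

* the flask that ends with the higher amount of product, in percent of the starting material charged, or "neither" when 2 percentage points or less lies between them (Sunday's / Saturday's / neither)
* final product, as a percentage of the starting material charged, in Sunday's
* final product, as a percentage of the starting material charged, in Saturday's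

The last readings give τ = 366 min in teal, 508 min in green and 232 min in blue. Binding of A and then of second substrate B suggests τ = (c + bA)/B. Teal and green share their B, so they give b = 52.6 min and c = 1750 M·s. Blue, left out of this, is then reckoned at 230 min.

Saturday's comes to τ = 345 min. Sunday's time constant τ comes to 113 min, though its B lies beyond that of the earlier runs. This reckoning therefore gives 13.5 % for Saturday's and 35.9 % for Sunday's.

The forecast also names Sunday's, but with a lower 26 % (17 % to 34 %) against 13 % (10 % to 16 %) for Saturday's, judging of second substrate “so there is little saturation in it”.

The flasks give 17.6 % in Sunday's and 12.3 % in Saturday's, so Sunday's ends higher, but below this reckoning.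

    second substrate + starting complex ⇌ ternary complex (K = 5.70 M⁻¹, k = 3900 M⁻¹ s⁻¹)
    starting material + enzyme ⇌ starting complex (K = 5.60 M⁻¹, k = 89.7 M⁻¹ s⁻¹)
    ternary complex ⇌ enzyme + product (K = 0.110 M, k = 1.81 s⁻¹)

Sunday's result means τ = 258 min, an excess of 145 min over the reckoned value. At 50.0 min in Sunday's, ternary complex holds 51.6 % of the enzyme, its resting state. The product still missing in Sunday's owes partly to the falling back of ternary complex to second substrate and starting complex, partly to the time allowed: without that falling back Sunday's gives 32.3 %, and left until 500 min it gives 47.4 %.

A neighbouring flask is Sunday's with 0.10 M of B. The formula plus the excess, carried unchanged, gives τ = 596 min, hence 8.05 %; the flask gives 7.24 %.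

The earlier runs and the new flask come from a simulation on assumed constants, and the scatter is random.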